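A one-step world, with one irreversible step and one time constant, takes the whole charge of starting material, the limiting reagent, into product. These flasks stop short of that, and the question is how far the ash run gets.

| flask | starting material | partner | time |
|---|---|---|---|
| alder | 0.150 M | 0.300 M |  |
| elm | 0.0600 M | 0.210 M |  |
| maple | 0.150 M | 0.900 M |  |
| ash | 0.0750 M | 0.900 M | 51 min |

- alder run (time / min: [product] / M): 8.5: 0.0166; 17: 0.0385; 26: 0.0541; 34: 0.0622; 42: 0.0660; 51: 0.0690
- elm run (time / min: [product] / M): 8.5: 0.0074; 17: 0.0148; 26: 0.0199; 34: 0.0233; 42: 0.0235; 51: 0.0238
- maple run (time / min: [product] / M): 8.5: 0.0392; 17: 0.0734; 26: 0.0929; 34: 0.1024; 42: 0.1069; 51: 0.1095

(standard deviation of a reading: 4 × 10⁻⁴ M)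

1. order of the initial rate in [starting material], near the charge of the alder run, the rate being that where two percent of its starting material are product (one fixed amount of product, the same in the runs compared)
2. order of the initial rate in [partner], near the charge of the alder run, the rate being that where two percent of its starting material are product
3. product in the ash run at 51 min, as a share of the starting material charged

- Overall: starting material + partner -> product.
- Constant volume, constant temperature.
- The analysis sees a species whether free or bound.
- "The second partner" is partner.
- An order is taken over about fifteen percent of the charge, up and down.

The ash run's neighbour is the maple run, with the same partner charge of 0.900 M and twice the starting material. At 51 min the maple run stands at 73.0% of its starting material. The alder run, with the same starting material but 0.300 M of partner, stands at a smaller 46.0% at that time.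

I read each run as a tank with two drains. Starting material leaves towards product at a rate that grows with partner, and towards something unseen at a rate that does not. In this picture both drains act on the same starting material, so the share of product is the mean partner level over that level plus a constant. From the maple run, with mean partner 0.845 M, the constant comes to 0.313 M. This is the crossing partner level, the concentration at which the two drains run equally fast, and partner over it is the selectivity factor. The alder run, with mean partner 0.265 M, gives 0.311 M on its own reading. The ash run uses less partner, so its mean level is 0.873 M, a little above the maple run's. I therefore commit to 73.6% for the ash run at 51 min, slightly above the maple run's share.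

The forecast gives orders of 0.8 in starting material and 0.6 in partner and 74.5% for the ash run, reading the stop differently from me: “The plateaus fit a reversible 1:1 reaction”. The flask gives orders of 0.36 in starting material and 0.59 in partner, and 74.0% in the ash run.

    starting material + partner ⇌ intermediate (1.776 M⁻¹ min⁻¹, 0.09060 min⁻¹)
    intermediate → product (0.07320 min⁻¹)
    starting material → decomposed substrate (0.2208 min⁻¹)
    2 starting material ⇌ idle substrate dimer, settled at all times (115.0 M⁻¹)

The rival drain is the decay of starting material to decomposed substrate, and the partner's drain runs through the intermediate. At the ash run's mean partner, the crossing as I read it puts 26.4% of the charge outside product at 51 min, and the flask has 26.0% of the ash run's charge outside product at that time. In the elm run, with mean partner 0.198 M, the same crossing gives 38.7%, and its last reading stands at 39.7%. The ash run without that decay reaches 96.2% instead of 74.0%, so the decay takes 22 percentage points, which is 85% of what is missing.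

The runs stem from a simulated flask for substances that don't exist, and the scatter is random.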